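**Retrosynthetic overview**
- The last step removes a MOM ether from O7. Before that, ring C is cut at two bonds, C3–C1' and O1–C2, which gives a ring B ortho-quinone diazide and a ring A 2-hydroxyaryl enaminone.
- The strategy rests on C1' of ring B, which sits between the hydroxyl-bearing carbons C2' and C6'. Ring B is therefore the enol of a cyclic 1,3-dione, and C1' can carry a diazo group and react as an electrophilic rhodium carbene.
- Ring B: the C3' prenyl comes from a Claisen shift of a 1,1-dimethylallyl ether on a 2-nitro-5-methoxyresorcinol. The nitro group blocks C1' during the shift and is then converted to the diazo group (NO2, NH2, N2).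
- Ring A: 2,4-dihydroxyacetophenone, MOM-protected at the future O7, is condensed with DMF dimethyl acetal, which supplies C2.
- Ring order: rings A and B are purchased benzenes. Ring C is the only ring formed, in the fragment union, and deprotection follows.

Key step: step 10

Assumption: the quinone diazide is drawn as one hydroxy-dienone tautomer; the other tautomer and the diazonium phenolate form are the same compound and give the same carbene.

Step 1
Reactants: 1 2,4-dihydroxyacetophenone
Product: 2 2-hydroxy-4-(methoxymethoxy)acetophenone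
Conditions: MOMCl (1.1 equiv), K2CO3, acetone, 0 °C to rt
Reagents that add atoms: chloromethyl methyl ether (MOMCl), COCCl
Why: Williamson-type O-alkylation should be selective for the 4-hydroxyl because the 2-hydroxyl is held in a hydrogen bond to the acetyl carbonyl and is much less nucleophilic.

Step 2
Reactants: 2 2-hydroxy-4-(methoxymethoxy)acetophenone; 3 N,N-dimethylformamide dimethyl acetal
Product: 4 (E)-3-(dimethylamino)-1-[2-hydroxy-4-(methoxymethoxy)phenyl]prop-2-en-1-one
Conditions: 3 (1.5 equiv), toluene, 100 °C
Reagents that add atoms: none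
Why: Condensation of the acidic acetyl methyl group with the amide acetal (enaminone formation) should give the E vinylogous amide and supply the carbon that becomes C2, while the MOM ether keeps the 4-oxygen from being methylated by the acetal.

Step 3
Reactants: 5 1,3,5-trimethoxy-2-nitrobenzene
Product: 6 5-methoxy-2-nitrobenzene-1,3-diol
Conditions: AlCl3 (3 equiv), CH2Cl2, 0 °C to reflux; then ice, 1 M HCl
Reagents that add atoms: none
Why: Lewis-acid ether cleavage should be directed by chelation of aluminium between a nitro oxygen and each ortho methoxy oxygen, so chloride removes the two flanking methyl groups while the para methoxy group, which cannot chelate, stays.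

Step 4
Reactants: 7 2-methylbut-3-yn-2-ol
Product: 8 methyl 2-methylbut-3-yn-2-yl carbonate
Conditions: n-BuLi (1.0 equiv), THF, −78 °C; then ClCO2Me, −78 °C to rt
Reagents that add atoms: methyl chloroformate, COC(=O)Cl
Why: Acylation of the lithium alkoxide of a tertiary propargylic alcohol with a chloroformate is a standard carbonate synthesis, and with one equivalent of base the alkoxide forms in preference to the acetylide.

Step 5
Reactants: 6 5-methoxy-2-nitrobenzene-1,3-diol; 8 methyl 2-methylbut-3-yn-2-yl carbonate
Product: 9 3-(2-methylbut-3-yn-2-yloxy)-5-methoxy-2-nitrophenol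
Conditions: CuCl2 (divalent copper, 5 mol %), DBU (1.2 equiv), MeCN, 0 °C to rt, 8 (1.05 equiv) added slowly
Reagents that add atoms: none
Why: Copper-catalysed propargylic etherification should proceed through a copper acetylide that expels methyl carbonate and is attacked by the phenoxide at the tertiary carbon; the diol is symmetric, so either hydroxyl gives the same ether, and one equivalent of carbonate together with the crowding next to the nitro group should hold the reaction at mono-alkylation.

Step 6
Reactants: 9 3-(2-methylbut-3-yn-2-yloxy)-5-methoxy-2-nitrophenol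
Product: 10 3-(2-methylbut-3-en-2-yloxy)-5-methoxy-2-nitrophenol
Conditions: H2 (1 atm), Pd/CaCO3 poisoned with Pb(OAc)2 (Lindlar catalyst), quinoline, EtOAc, rt, stopped after one equivalent of H2
Reagents that add atoms: none
Why: Lindlar semi-hydrogenation should stop at the alkene on the poisoned catalyst, and an aryl nitro group is reduced far more slowly than a terminal alkyne under these conditions.

Step 7
Reactants: 10 3-(2-methylbut-3-en-2-yloxy)-5-methoxy-2-nitrophenol
Product: 11 5-methoxy-4-(3-methylbut-2-enyl)-2-nitrobenzene-1,3-diol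
Conditions: N,N-diethylaniline, 130 °C, argon
Reagents that add atoms: none
Why: The aromatic Claisen rearrangement ([3,3] sigmatropic shift) of the 1,1-dimethylallyl ether should deliver the allyl unit with inversion, as a prenyl group, to the only unsubstituted ortho carbon (the other is blocked by the nitro group), and the amine solvent buffers the acidic nitrophenol against chroman formation.

Step 8
Reactants: 11 5-methoxy-4-(3-methylbut-2-enyl)-2-nitrobenzene-1,3-diol
Product: 12 2-amino-5-methoxy-4-(3-methylbut-2-enyl)benzene-1,3-diol
Conditions: Na2S2O4 (4 equiv), THF/H2O, rt to 40 °C, argon; crude amine used at once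
Reagents that add atoms: none
Why: Dithionite reduction of a nitroarene to the aniline is chemoselective and, unlike catalytic hydrogenation, should leave the trisubstituted alkene and the aryl ethers untouched.

Step 9
Reactants: 12 2-amino-5-methoxy-4-(3-methylbut-2-enyl)benzene-1,3-diol
Product: 14 2-diazo-3-hydroxy-5-methoxy-6-(3-methylbut-2-enyl)cyclohexa-3,5-dien-1-one (ortho-quinone diazide), via arenediazonium chloride 13 (not isolated)
Conditions: NaNO2 (1.05 equiv), 1 M HCl, THF/H2O, 0 °C, dark; then NaHCO3 to pH 6–7, extraction into CH2Cl2, solution used at once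
Reagents that add atoms: sodium nitrite, [Na+].[O-]N=O
Why: Diazotization of an ortho-aminophenol gives the arenediazonium salt, which on neutralization loses a phenolic proton to form the neutral ortho-quinone diazide, and the short contact with cold dilute acid should spare the prenyl group.

Step 10
Reactants: 14 2-diazo-3-hydroxy-5-methoxy-6-(3-methylbut-2-enyl)cyclohexa-3,5-dien-1-one; 4 (E)-3-(dimethylamino)-1-[2-hydroxy-4-(methoxymethoxy)phenyl]prop-2-en-1-one
Product: 16 3-[2,6-dihydroxy-4-methoxy-3-(3-methylbut-2-enyl)phenyl]-7-(methoxymethoxy)-4H-chromen-4-one, via C-arylated enaminone 15 (not isolated)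
Conditions: Rh2(OAc)4 (divalent rhodium, 2 mol %), 4 (2.5 equiv), 1,2-dichloroethane, 60 °C, 14 added over several hours, dark, argon; then AcOH (5 equiv), 60 °C
Reagents that add atoms: none
Why: Proposed new method: Rh2(OAc)4 should expel N2 from 14 to give a quinoid rhodium carbene that is electrophilic at C1', which the strongly nucleophilic alpha carbon of the vinylogous amide 4 attacks to form the C3–C1' bond; loss of rhodium with proton transfer aromatizes ring B and leaves the C-arylated enaminone 15 or its iminium tautomer. The chelated ring A phenol then adds to the beta carbon (6-exo-trig on the iminium, formally a 6-endo oxa-Michael addition on the enaminone) and dimethylamine is eliminated, which closes ring C as the 4-pyranone through the O1–C2 bond. The closest known reaction types are the Rh2(OAc)4-catalysed C–H functionalization of enaminones and other electron-rich alkenes by carbenes from 2-diazo-1,3-diones and quinone diazides, and the domino alpha-functionalization and cyclization of 2-hydroxyaryl enaminones to 3-substituted chromones. No stereocenter is formed and the enaminone geometry is lost on closure. The step needs chemoselectivity for the enaminone over the prenyl alkene and the O–H bonds, which the far higher pi nucleophilicity of the enaminone, its excess and the slow addition of the diazide should secure; it also needs closure by the ring A oxygen and not by a ring B oxygen, and here the competing five-membered closure is reversible before dimethylamine is lost, so the acid finish is expected to drain material to the conjugated chromone, in line with the known Lewis-acid-promoted reorganization of 3-(2-hydroxyaroyl)benzofurans to 2'-hydroxyisoflavones.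

Step 11
Reactants: 16 3-[2,6-dihydroxy-4-methoxy-3-(3-methylbut-2-enyl)phenyl]-7-(methoxymethoxy)-4H-chromen-4-one
Product: 17 7-hydroxy-3-[2,6-dihydroxy-4-methoxy-3-(3-methylbut-2-enyl)phenyl]-4H-chromen-4-one (CNP0170909.0)
Conditions: 1 M HCl in MeOH, rt
Reagents that add atoms: none
Why: Acid-catalysed acetal exchange with methanol should remove the MOM group under conditions (dilute acid, room temperature, short time) in which hydroalkoxylation of the prenyl alkene by the neighbouring 2'-hydroxyl to a chroman is slow.

**Compound list**
1 | 2,4-dihydroxyacetophenone | CC(=O)c1ccc(O)cc1O | starting material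
2 | 2-hydroxy-4-(methoxymethoxy)acetophenone | CC(=O)c1ccc(OCOC)cc1O | intermediate
3 | N,N-dimethylformamide dimethyl acetal | COC(OC)N(C)C | starting material
4 | (E)-3-(dimethylamino)-1-[2-hydroxy-4-(methoxymethoxy)phenyl]prop-2-en-1-one | CN(C)/C=C/C(=O)c1ccc(OCOC)cc1O | intermediate
5 | 1,3,5-trimethoxy-2-nitrobenzene | COc1cc(OC)c([N+](=O)[O-])c(OC)c1 | starting material
6 | 5-methoxy-2-nitrobenzene-1,3-diol | COc1cc(O)c([N+](=O)[O-])c(O)c1 | intermediate
7 | 2-methylbut-3-yn-2-ol | C#CC(C)(C)O | starting material
8 | methyl 2-methylbut-3-yn-2-yl carbonate | C#CC(C)(C)OC(=O)OC | intermediate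
9 | 3-(2-methylbut-3-yn-2-yloxy)-5-methoxy-2-nitrophenol | COc1cc(O)c([N+](=O)[O-])c(OC(C)(C)C#C)c1 | intermediate
10 | 3-(2-methylbut-3-en-2-yloxy)-5-methoxy-2-nitrophenol | COc1cc(O)c([N+](=O)[O-])c(OC(C)(C)C=C)c1 | intermediate
11 | 5-methoxy-4-(3-methylbut-2-enyl)-2-nitrobenzene-1,3-diol | COc1cc(O)c([N+](=O)[O-])c(O)c1CC=C(C)C | intermediate
12 | 2-amino-5-methoxy-4-(3-methylbut-2-enyl)benzene-1,3-diol | COc1cc(O)c(N)c(O)c1CC=C(C)C | intermediate
13 | 2,6-dihydroxy-4-methoxy-3-(3-methylbut-2-enyl)benzenediazonium chloride (not isolated) | COc1cc(O)c([N+]#N)c(O)c1CC=C(C)C.[Cl-] | intermediate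
14 | 2-diazo-3-hydroxy-5-methoxy-6-(3-methylbut-2-enyl)cyclohexa-3,5-dien-1-one (ortho-quinone diazide) | COC1=C(CC=C(C)C)C(=O)C(=[N+]=[N-])C(O)=C1 | intermediate
15 | 3-(dimethylamino)-2-[2,6-dihydroxy-4-methoxy-3-(3-methylbut-2-enyl)phenyl]-1-[2-hydroxy-4-(methoxymethoxy)phenyl]prop-2-en-1-one (C-arylated enaminone, alkene geometry not fixed, not isolated) | CN(C)C=C(C(=O)c1ccc(OCOC)cc1O)c1c(O)cc(OC)c(CC=C(C)C)c1O | intermediate
16 | 3-[2,6-dihydroxy-4-methoxy-3-(3-methylbut-2-enyl)phenyl]-7-(methoxymethoxy)-4H-chromen-4-one | COc1cc(O)c(-c2coc3cc(OCOC)ccc3c2=O)c(O)c1CC=C(C)C | intermediate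
17 | 7-hydroxy-3-[2,6-dihydroxy-4-methoxy-3-(3-methylbut-2-enyl)phenyl]-4H-chromen-4-one (CNP0170909.0) | COc1cc(O)c(-c2coc3cc(O)ccc3c2=O)c(O)c1CC=C(C)C | target

Total step count: 11.
Longest linear sequence: 8 steps (steps 3, 5, 6, 7, 8, 9, 10 and 11, from 5 to 17).

**Steps most likely to fail**

Step 10 (key step). The ring could close through a ring B oxygen to a five-membered furan instead of through the ring A oxygen. The carbene could also be lost to O–H insertion, dimerization or Wolff ring contraction, and the prenyl alkene could be attacked. The fallback uses known chemistry, sets out from 4 and 14, and comes back to the route at 17. Enaminone 4 is cyclized with I2 and pyridine in CHCl3 to 3-iodo-7-(methoxymethoxy)-4H-chromen-4-one F1. Quinone diazide 14 is protonated and treated with KI (TsOH, MeCN/H2O, 0 °C to rt, Sandmeyer-type iododediazoniation) to give 2-iodo-5-methoxy-4-(3-methylbut-2-enyl)benzene-1,3-diol F2. F2 is protected with MOMCl and iPr2NEt as 2-iodo-5-methoxy-1,3-bis(methoxymethoxy)-4-(3-methylbut-2-enyl)benzene F3. Iodine–magnesium exchange (iPrMgCl·LiCl, THF, −20 °C) and trapping with 2-isopropoxy-4,4,5,5-tetramethyl-1,3,2-dioxaborolane then give 2-[4-methoxy-2,6-bis(methoxymethoxy)-3-(3-methylbut-2-enyl)phenyl]-4,4,5,5-tetramethyl-1,3,2-dioxaborolane F4. Suzuki–Miyaura coupling of F1 with F4 (Pd(OAc)2, SPhos, K3PO4, toluene/H2O, 80 °C) should give 3-[4-methoxy-2,6-bis(methoxymethoxy)-3-(3-methylbut-2-enyl)phenyl]-7-(methoxymethoxy)-4H-chromen-4-one F5. HCl in MeOH then removes all three MOM groups to give 17.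

Step 9. Nitrous acid could oxidize the electron-rich aminoresorcinol, nitrosate the ring at the free C5' position, or attack the prenyl alkene before the amine is diazotized. The fallback masks both phenols so that the amine is diazotized as an ordinary aniline. It sets out from 11 and comes back at 14. Both hydroxyls of 11 are silylated (TBSOTf, 2,6-lutidine, CH2Cl2) to 1,3-bis(tert-butyldimethylsilyloxy)-5-methoxy-4-(3-methylbut-2-enyl)-2-nitrobenzene F6. Zn and NH4Cl in THF/H2O reduce the nitro group to 2,6-bis(tert-butyldimethylsilyloxy)-4-methoxy-3-(3-methylbut-2-enyl)aniline F7. Anhydrous diazotization (NOBF4, MeCN, −30 °C) gives 2,6-bis(tert-butyldimethylsilyloxy)-4-methoxy-3-(3-methylbut-2-enyl)benzenediazonium tetrafluoroborate F8. Aqueous NaHCO3 in THF then cleaves the two silyl ethers, which are activated by the diazonium group, and releases 14.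

Step 5. O-alkylation of the hindered, weakly nucleophilic nitrophenoxide could be slow, could run on to the bis-ether, or the tertiary ether could ionize back to the phenoxide. The fallback builds the allyl ether directly and also bypasses the semi-hydrogenation of step 6. It sets out from 6 and comes back at 10. tert-Butyl 2-methylbut-3-en-2-yl carbonate F9 is prepared from 2-methylbut-3-en-2-ol and Boc2O (n-BuLi, THF). Decarboxylative O-allylation of 6 with F9 under Pd(PPh3)4 catalysis (zerovalent palladium, THF, 0 °C, Tsuji–Trost reaction) should give the tertiary ether 10 by kinetic attack of the phenoxide at the more substituted allyl terminus.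

Further compounds
F1 | step 10 | 3-iodo-7-(methoxymethoxy)-4H-chromen-4-one | COCOc1ccc2c(c1)occ(I)c2=O
F2 | step 10 | 2-iodo-5-methoxy-4-(3-methylbut-2-enyl)benzene-1,3-diol | COc1cc(O)c(I)c(O)c1CC=C(C)C
F3 | step 10 | 2-iodo-5-methoxy-1,3-bis(methoxymethoxy)-4-(3-methylbut-2-enyl)benzene | COCOc1cc(OC)c(CC=C(C)C)c(OCOC)c1I
F4 | step 10 | 2-[4-methoxy-2,6-bis(methoxymethoxy)-3-(3-methylbut-2-enyl)phenyl]-4,4,5,5-tetramethyl-1,3,2-dioxaborolane | COCOc1cc(OC)c(CC=C(C)C)c(OCOC)c1B1OC(C)(C)C(C)(C)O1
F5 | step 10 | 3-[4-methoxy-2,6-bis(methoxymethoxy)-3-(3-methylbut-2-enyl)phenyl]-7-(methoxymethoxy)-4H-chromen-4-one | COCOc1ccc2c(c1)occ(-c1c(OCOC)cc(OC)c(CC=C(C)C)c1OCOC)c2=O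
F6 | step 9 | 1,3-bis(tert-butyldimethylsilyloxy)-5-methoxy-4-(3-methylbut-2-enyl)-2-nitrobenzene | COc1cc(O[Si](C)(C)C(C)(C)C)c([N+](=O)[O-])c(O[Si](C)(C)C(C)(C)C)c1CC=C(C)C
F7 | step 9 | 2,6-bis(tert-butyldimethylsilyloxy)-4-methoxy-3-(3-methylbut-2-enyl)aniline | COc1cc(O[Si](C)(C)C(C)(C)C)c(N)c(O[Si](C)(C)C(C)(C)C)c1CC=C(C)C
F8 | step 9 | 2,6-bis(tert-butyldimethylsilyloxy)-4-methoxy-3-(3-methylbut-2-enyl)benzenediazonium tetrafluoroborate | COc1cc(O[Si](C)(C)C(C)(C)C)c([N+]#N)c(O[Si](C)(C)C(C)(C)C)c1CC=C(C)C.F[B-](F)(F)F
F9 | step 5 | tert-butyl 2-methylbut-3-en-2-yl carbonate | C=CC(C)(C)OC(=O)OC(C)(C)C
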